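**Retrosynthetic overview**
Labdane numbering is used (decalin C1–C10, O on C2, gem-dimethyl C4, ring fusion C5/C10, C7=C8, side chain C11–C15 on C9, C17 = methyl on C8, C20 = methyl on C10). Target ⇒ C15 methyl ester (esterase hydrolysis) ⇒ C2 alcohol + angelic acid (mixed-anhydride esterification).
Side chain: C11–C12 by Wittig reaction of a C11 aldehyde with a C12–C15 ylide (C13 from methyl (R)-3-methylglutarate), then diimide; the C7=C8 alkene with its C17 methyl comes from 1,4-reduction of an exocyclic C6=C7–C8=C17H2 diene.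
Key disconnection: ring B is a cyclohexene in which C9–C10 (C20 and C11 trans) is a two-carbon unit, C5–C6–C7–C8 (C17 on sp2 C8) a four-carbon unit, and C1–C4 of ring A a four-atom bridge from C10 to C5. Cutting C5–C10 and C8–C9 (retro intramolecular [4+2]) therefore opens rings A and B together to an acyclic vinylallene Z-enoate whose only stereocentre is C2.
Triene ⇒ E-vinyl iodide + allenylstannane (Stille); Z-enoate ⇒ ynoate + Me2CuLi; carbon chain ⇒ isobutyronitrile + (S)-epichlorohydrin + acetylide.
Ring order: rings A and B are formed together in the key step; no other ring is built.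
Key step: step 9

Remark: methyl (R)-3-methylglutarate (the mono-ester), (S)-epichlorohydrin, angelic acid and tributyl(propa-1,2-dienyl)stannane are taken as catalogue compounds; the CIP letter of the C2 carbinol carbon changes along the route only because substituent priorities change, its spatial arrangement is never touched.

Step 1
Reactants: 1 isobutyronitrile; 2 (S)-epichlorohydrin
Product: 4 (S)-2,2-dimethyl-3-(oxiran-2-yl)propanenitrile, via lithium chlorohydrin alkoxide 3 (not isolated)
Conditions: LiN(i-Pr)2 (commercial solution), THF, −78 °C; then 2 (2 equiv, inverse addition), −78 °C to rt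
Reagents that add atoms: none
Why: The lithiated nitrile opens the epoxide terminus of 2 and the alkoxide so formed displaces chloride (epoxide opening then intramolecular Williamson closure), which builds the quaternary C4 and relocates the epoxide without touching the stereocentre taken from the chiral pool.

Step 2
Reactants: 4
Product: 5 (R)-4-hydroxy-2,2-dimethylhept-6-ynenitrile
Conditions: LiC≡CH·H2NCH2CH2NH2, DMSO, 15 °C to rt; aq. NH4Cl
Reagents that add atoms: lithium acetylide–ethylenediamine complex, [Li+].[C-]#C.NCCN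
Why: SN2 opening of the terminal epoxide at its unhindered CH2 by acetylide (epoxide alkynylation) attaches C1, C10 and C9 and leaves the C2 configuration unchanged.

Step 3
Reactants: 5
Product: 6 (R)-4-((tert-butyldimethylsilyl)oxy)-2,2-dimethylhept-6-ynenitrile
Conditions: TBSCl, imidazole, DMF, rt
Reagents that add atoms: tert-butyldimethylsilyl chloride, CC(C)(C)[Si](C)(C)Cl
Why: Standard silyl ether formation; the bulky TBS ether prevents lactonisation onto the later Z-enoate and later serves as the equatorial control element of the key step.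

Step 4
Reactants: 6
Product: 8 (R)-4-((tert-butyldimethylsilyl)oxy)-2,2-dimethylhept-6-ynal, via N-diisobutylaluminio aldimine 7 (not isolated)
Conditions: i-Bu2AlH (1.3 equiv), toluene, −78 °C; then aq. citric acid, 0 °C
Reagents that add atoms: water, O
Why: i-Bu2AlH adds once to the hindered nitrile to give a stable aluminium aldimide that is hydrolysed to the aldehyde on work-up (nitrile half-reduction); the quaternary α-carbon excludes enolisation.

Step 5
Reactants: 8
Product: 9 (R,E)-tert-butyl((1-iodo-3,3-dimethyloct-1-en-7-yn-5-yl)oxy)dimethylsilane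
Conditions: CrCl2 (6 equiv), CHI3 (2 equiv), THF–dioxane, 0 °C to rt
Reagents that add atoms: iodoform, IC(I)I
Why: Takai olefination of the non-enolisable α-quaternary aldehyde through the geminal dichromium reagent should give the E-vinyl iodide (C6), E-selectivity being best for hindered aldehydes; alkyne and silyl ether are inert.

Step 6
Reactants: 9
Product: 11 methyl (S,E)-5-((tert-butyldimethylsilyl)oxy)-9-iodo-7,7-dimethylnon-8-en-2-ynoate, via alkynylmagnesium bromide 10 (not isolated)
Conditions: EtMgBr, THF, 0 °C to rt; then ClCO2Me, −78 to 0 °C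
Reagents that add atoms: methyl chloroformate, COC(=O)Cl
Why: Deprotonation of the terminal alkyne by EtMgBr and C-acylation of the alkynyl Grignard reagent with the chloroformate installs C11 as the ynoate; EtMgBr does not exchange with the vinyl iodide.

Step 7
Reactants: 11
Product: 13 methyl (2Z,5R,8E)-5-((tert-butyldimethylsilyl)oxy)-9-iodo-3,7,7-trimethylnona-2,8-dienoate, via lithium alkenyl(methyl)cuprate 12 (not isolated)
Conditions: Me2CuLi (from MeLi and CuI, 1.3 equiv), THF, −78 °C; MeOH then aq. NH4Cl at −78 °C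
Reagents that add atoms: lithium dimethylcuprate, [Li+].C[Cu-]C
Why: Syn-carbocupration of the ynoate at −78 °C and protonation of the alkenylcuprate with retention places the new C20 methyl trans to the ester, so that the chain (C1) is cis to CO2Me (Z) as the key step requires.

Step 8
Reactants: 13; 14 tributyl(propa-1,2-dienyl)stannane
Product: 15 methyl (2Z,5R,8E)-5-((tert-butyldimethylsilyl)oxy)-3,7,7-trimethyldodeca-2,8,10,11-tetraenoate
Conditions: Pd2(dba)3 (2.5 mol %), AsPh3 (20 mol %), DMF, rt, dark
Reagents that add atoms: none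
Why: Stille coupling transfers the allenyl group (C7, C8, C17) to the E-vinyl iodide with retention of alkene geometry; the neutral conditions leave the Z-enoate untouched.

Step 9
Reactants: 15
Product: 16 methyl (1R,4aR,7S,8aS)-7-((tert-butyldimethylsilyl)oxy)-5,5,8a-trimethyl-2-methylene-1,2,4a,5,6,7,8,8a-octahydronaphthalene-1-carboxylate
Conditions: toluene (0.01 M), BHT (5 mol %), 110–130 °C, sealed tube
Reagents that add atoms: none
Why: Thermal intramolecular [4+2] cycloaddition (type 1 intramolecular Diels–Alder reaction; closest precedent: cycloadditions of vinylallenes and of 1,3,9-decatrienoates): the C5=C6–C7=C8 diene of the vinylallene adds suprafacially to the Z-enoate C9=C10, forming C5–C10 and C8–C9 in one concerted, asynchronous event, while the orthogonal C8=C17 π bond remains as an exocyclic methylene so that C8 never becomes a stereocentre. Ring B closes as the six-membered cycloadduct ring and ring A closes through the same C5–C10 bond across the four-atom C1–C4 tether (fused six/six closure through a chair-like tether). C9 and C10 are fixed by the Z geometry of the dienophile (C20 methyl and C11 end up trans), and the cis ring fusion at C5/C10 by the endo transition state in which the ester, and with it C1, lies under the diene while the C10 methyl points away from it. The absolute sense comes from C2: in the chair-like tether the OTBS group must be equatorial, because an axial OTBS would be syn-axial to both the axial C4 methyl and the C10 methyl, and this places C2–O anti to C20 as in the target. The step needs endo over exo addition and one diene face; the Z-ester, the gem-dimethyl group next to the diene (which also excludes a [1,5]-hydrogen shift of the vinylallene and favours ring closure) and the C2 silyl ether should secure them, and the tether fixes the regiochemistry.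

Step 10
Reactants: 16
Product: 17 [(1R,4aR,7S,8aS)-7-((tert-butyldimethylsilyl)oxy)-5,5,8a-trimethyl-2-methylene-1,2,4a,5,6,7,8,8a-octahydronaphthalen-1-yl]methanol
Conditions: LiAlH4, Et2O, 0 °C
Reagents that add atoms: none
Why: Hydride reduction of the hindered ester to the primary alcohol removes the only group that would not survive the dissolving-metal step; the diene (not conjugated with the ester) and the silyl ether are inert.

Step 11
Reactants: 17
Product: 18 [(1R,4aR,7S,8aS)-7-((tert-butyldimethylsilyl)oxy)-2,5,5,8a-tetramethyl-1,4,4a,5,6,7,8,8a-octahydronaphthalen-1-yl]methanol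
Conditions: Li (5 equiv), NH3(l)–THF, t-BuOH (3 equiv), −78 °C; then solid NH4Cl
Reagents that add atoms: none
Why: Dissolving-metal (Birch-type) 1,4-reduction of the conjugated exocyclic diene: electron transfer, protonation at the terminal CH2 (C17) and then at the less substituted allyl terminus C6 should leave the trisubstituted C7=C8 alkene with its C17 methyl, while the isolated product alkene, the alkoxide and the silyl ether are not reduced.

Step 12
Reactants: 18
Product: 19 (1R,4aR,7S,8aS)-7-((tert-butyldimethylsilyl)oxy)-2,5,5,8a-tetramethyl-1,4,4a,5,6,7,8,8a-octahydronaphthalene-1-carbaldehyde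
Conditions: Dess–Martin periodinane, pyridine, CH2Cl2, 0 °C to rt
Reagents that add atoms: none
Why: Dess–Martin oxidation under buffered, non-basic conditions should give the C11 aldehyde without epimerising the α-stereocentre C9 or moving the β,γ-alkene into conjugation.

Step 13
Reactants: 20 methyl (R)-3-methylglutarate [(R)-5-methoxy-3-methyl-5-oxopentanoic acid]
Product: 21 methyl (S)-4-iodo-3-methylbutanoate
Conditions: PhI(OAc)2, I2, cyclohexane, hν (tungsten lamp), reflux
Reagents that add atoms: iodine, II
Why: Hypervalent-iodine iododecarboxylation (Suárez conditions, a Hunsdiecker-type radical chain through the acyl hypoiodite) replaces CO2H by iodine; the radical sits on C12, so the neighbouring C13 stereocentre from the chiral pool is untouched.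

Step 14
Reactants: 21
Product: 22 (S)-(4-methoxy-2-methyl-4-oxobutyl)triphenylphosphonium iodide
Conditions: PPh3, MeCN, reflux
Reagents that add atoms: triphenylphosphine, c1ccc(cc1)P(c1ccccc1)c1ccccc1
Why: SN2 quaternisation of PPh3 by the primary iodide gives the Wittig salt.

Step 15
Reactants: 19; 22
Product: 24 methyl (3S,4Z)-5-[(1R,4aR,7S,8aS)-7-((tert-butyldimethylsilyl)oxy)-2,5,5,8a-tetramethyl-1,4,4a,5,6,7,8,8a-octahydronaphthalen-1-yl]-3-methylpent-4-enoate, via phosphorus ylide 23 (not isolated)
Conditions: 22, NaN(SiMe3)2, THF, −78 to 0 °C; then 19, −78 °C to rt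
Reagents that add atoms: none
Why: Wittig olefination with the non-stabilised ylide, formed before the aldehyde is added so that enolisation of 19 is kept down, joins C11 to C12 (Z-alkene, geometry irrelevant) and brings in C13 with the configuration of 20.

Step 16
Reactants: 24
Product: 25 methyl (3R)-5-[(1R,4aR,7S,8aS)-7-((tert-butyldimethylsilyl)oxy)-2,5,5,8a-tetramethyl-1,4,4a,5,6,7,8,8a-octahydronaphthalen-1-yl]-3-methylpentanoate
Conditions: 2-nitrobenzenesulfonylhydrazide (excess), Et3N, CH2Cl2, rt
Reagents that add atoms: none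
Why: Diimide reduction (concerted syn transfer of H2) should saturate the disubstituted C11=C12 alkene but not the trisubstituted ring alkene and, being metal-free, cannot move the C7=C8 bond.

Step 17
Reactants: 25
Product: 26 methyl (3R)-5-[(1R,4aR,7S,8aS)-7-hydroxy-2,5,5,8a-tetramethyl-1,4,4a,5,6,7,8,8a-octahydronaphthalen-1-yl]-3-methylpentanoate
Conditions: HF·pyridine, pyridine–THF, 0 °C to rt
Reagents that add atoms: none
Why: Fluoride cleavage of the secondary silyl ether (Si–F bond formation) frees the C2 alcohol; the methyl ester and the alkene are unaffected under these buffered conditions.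

Step 18
Reactants: 26; 27 angelic acid [(Z)-2-methylbut-2-enoic acid]
Product: 28 (2S,4aR,8R,8aS)-8-[(3R)-5-methoxy-3-methyl-5-oxopentyl]-4,4,7,8a-tetramethyl-1,2,3,4,4a,5,8,8a-octahydronaphthalen-2-yl (Z)-2-methylbut-2-enoate
Conditions: 27, 2,4,6-trichlorobenzoyl chloride, Et3N, toluene, rt; then 26, 75 °C
Reagents that add atoms: none
Why: Yamaguchi-type esterification through the mixed 2,4,6-trichlorobenzoic anhydride, without a nucleophilic catalyst, should acylate the equatorial C2 alcohol while keeping the Z geometry of the angelate (no isomerisation to tiglate).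

Step 19
Reactants: 28
Product: 29 (3R)-5-[(1R,4aR,7S,8aS)-2,5,5,8a-tetramethyl-7-{[(Z)-2-methylbut-2-enoyl]oxy}-1,4,4a,5,6,7,8,8a-octahydronaphthalen-1-yl]-3-methylpentanoic acid (CNP0248298.1)
Conditions: pig liver esterase (a carboxylesterase), phosphate buffer pH 7.5–DMSO (9:1), 30 °C
Reagents that add atoms: water, O
Why: Enzymatic ester hydrolysis by a carboxylesterase (serine hydrolase) at neutral pH should cleave the unhindered methyl ester of the primary chain, whereas the hindered secondary α-branched enoate is a poor substrate and is not exposed to hydroxide, which could isomerise it.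

**Compound list**
1 | isobutyronitrile | CC(C)C#N | starting material
2 | (S)-epichlorohydrin | ClC[C@@H]1CO1 | starting material
3 | lithium (S)-1-chloro-4-cyano-4-methylpentan-2-olate | [Li+].N#CC(C)(C)C[C@H]([O-])CCl | intermediate (not isolated)
4 | (S)-2,2-dimethyl-3-(oxiran-2-yl)propanenitrile | N#CC(C)(C)C[C@H]1CO1 | intermediate
5 | (R)-4-hydroxy-2,2-dimethylhept-6-ynenitrile | N#CC(C)(C)C[C@H](O)CC#C | intermediate
6 | (R)-4-((tert-butyldimethylsilyl)oxy)-2,2-dimethylhept-6-ynenitrile | N#CC(C)(C)C[C@H](O[Si](C)(C)C(C)(C)C)CC#C | intermediate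
7 | N-diisobutylaluminio aldimine of 8 (R) | CC(C)C[Al](CC(C)C)N=CC(C)(C)C[C@H](O[Si](C)(C)C(C)(C)C)CC#C | intermediate (not isolated)
8 | (R)-4-((tert-butyldimethylsilyl)oxy)-2,2-dimethylhept-6-ynal | O=CC(C)(C)C[C@H](O[Si](C)(C)C(C)(C)C)CC#C | intermediate
9 | (R,E)-tert-butyl((1-iodo-3,3-dimethyloct-1-en-7-yn-5-yl)oxy)dimethylsilane | I/C=C/C(C)(C)C[C@H](O[Si](C)(C)C(C)(C)C)CC#C | intermediate
10 | bromomagnesium acetylide of 9 | I/C=C/C(C)(C)C[C@H](O[Si](C)(C)C(C)(C)C)CC#C[Mg]Br | intermediate (not isolated)
11 | methyl (S,E)-5-((tert-butyldimethylsilyl)oxy)-9-iodo-7,7-dimethylnon-8-en-2-ynoate | I/C=C/C(C)(C)C[C@H](O[Si](C)(C)C(C)(C)C)CC#CC(=O)OC | intermediate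
12 | lithium alkenyl(methyl)cuprate, syn-carbocupration adduct of 11 (Cu on C9, cis to the new methyl) | [Li+].I/C=C/C(C)(C)C[C@H](O[Si](C)(C)C(C)(C)C)C/C(C)=C(/[Cu-]C)C(=O)OC | intermediate (not isolated)
13 | methyl (2Z,5R,8E)-5-((tert-butyldimethylsilyl)oxy)-9-iodo-3,7,7-trimethylnona-2,8-dienoate | I/C=C/C(C)(C)C[C@H](O[Si](C)(C)C(C)(C)C)C/C(C)=C\C(=O)OC | intermediate
14 | tributyl(propa-1,2-dienyl)stannane | C=C=C[Sn](CCCC)(CCCC)CCCC | starting material
15 | methyl (2Z,5R,8E)-5-((tert-butyldimethylsilyl)oxy)-3,7,7-trimethyldodeca-2,8,10,11-tetraenoate | C=C=C/C=C/C(C)(C)C[C@H](O[Si](C)(C)C(C)(C)C)C/C(C)=C\C(=O)OC | intermediate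
16 | methyl (1R,4aR,7S,8aS)-7-((tert-butyldimethylsilyl)oxy)-5,5,8a-trimethyl-2-methylene-1,2,4a,5,6,7,8,8a-octahydronaphthalene-1-carboxylate | CC(C)(C)[Si](C)(C)O[C@H]1CC(C)(C)[C@H]2C=CC(=C)[C@@H](C(=O)OC)[C@@]2(C)C1 | intermediate
17 | [(1R,4aR,7S,8aS)-7-((tert-butyldimethylsilyl)oxy)-5,5,8a-trimethyl-2-methylene-1,2,4a,5,6,7,8,8a-octahydronaphthalen-1-yl]methanol | CC(C)(C)[Si](C)(C)O[C@H]1CC(C)(C)[C@H]2C=CC(=C)[C@@H](CO)[C@@]2(C)C1 | intermediate
18 | [(1R,4aR,7S,8aS)-7-((tert-butyldimethylsilyl)oxy)-2,5,5,8a-tetramethyl-1,4,4a,5,6,7,8,8a-octahydronaphthalen-1-yl]methanol | CC(C)(C)[Si](C)(C)O[C@H]1CC(C)(C)[C@H]2CC=C(C)[C@@H](CO)[C@@]2(C)C1 | intermediate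
19 | (1R,4aR,7S,8aS)-7-((tert-butyldimethylsilyl)oxy)-2,5,5,8a-tetramethyl-1,4,4a,5,6,7,8,8a-octahydronaphthalene-1-carbaldehyde | CC(C)(C)[Si](C)(C)O[C@H]1CC(C)(C)[C@H]2CC=C(C)[C@@H](C=O)[C@@]2(C)C1 | intermediate
20 | methyl (R)-3-methylglutarate [(R)-5-methoxy-3-methyl-5-oxopentanoic acid] | OC(=O)C[C@@H](C)CC(=O)OC | starting material
21 | methyl (S)-4-iodo-3-methylbutanoate | IC[C@@H](C)CC(=O)OC | intermediate
22 | (S)-(4-methoxy-2-methyl-4-oxobutyl)triphenylphosphonium iodide | [I-].COC(=O)C[C@H](C)C[P+](c1ccccc1)(c1ccccc1)c1ccccc1 | intermediate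
23 | methyl (S)-3-methyl-4-(triphenylphosphoranylidene)butanoate | COC(=O)C[C@H](C)C=P(c1ccccc1)(c1ccccc1)c1ccccc1 | intermediate (not isolated)
24 | methyl (3S,4Z)-5-[(1R,4aR,7S,8aS)-7-((tert-butyldimethylsilyl)oxy)-2,5,5,8a-tetramethyl-1,4,4a,5,6,7,8,8a-octahydronaphthalen-1-yl]-3-methylpent-4-enoate | CC(C)(C)[Si](C)(C)O[C@H]1CC(C)(C)[C@H]2CC=C(C)[C@@H](/C=C\[C@@H](C)CC(=O)OC)[C@@]2(C)C1 | intermediate
25 | methyl (3R)-5-[(1R,4aR,7S,8aS)-7-((tert-butyldimethylsilyl)oxy)-2,5,5,8a-tetramethyl-1,4,4a,5,6,7,8,8a-octahydronaphthalen-1-yl]-3-methylpentanoate | CC(C)(C)[Si](C)(C)O[C@H]1CC(C)(C)[C@H]2CC=C(C)[C@@H](CC[C@@H](C)CC(=O)OC)[C@@]2(C)C1 | intermediate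
26 | methyl (3R)-5-[(1R,4aR,7S,8aS)-7-hydroxy-2,5,5,8a-tetramethyl-1,4,4a,5,6,7,8,8a-octahydronaphthalen-1-yl]-3-methylpentanoate | O[C@H]1CC(C)(C)[C@H]2CC=C(C)[C@@H](CC[C@@H](C)CC(=O)OC)[C@@]2(C)C1 | intermediate
27 | angelic acid [(Z)-2-methylbut-2-enoic acid] | C/C=C(/C)C(=O)O | starting material
28 | (2S,4aR,8R,8aS)-8-[(3R)-5-methoxy-3-methyl-5-oxopentyl]-4,4,7,8a-tetramethyl-1,2,3,4,4a,5,8,8a-octahydronaphthalen-2-yl (Z)-2-methylbut-2-enoate | C/C=C(/C)C(=O)O[C@H]1CC(C)(C)[C@H]2CC=C(C)[C@@H](CC[C@@H](C)CC(=O)OC)[C@@]2(C)C1 | intermediate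
29 | (3R)-5-[(1R,4aR,7S,8aS)-2,5,5,8a-tetramethyl-7-{[(Z)-2-methylbut-2-enoyl]oxy}-1,4,4a,5,6,7,8,8a-octahydronaphthalen-1-yl]-3-methylpentanoic acid (CNP0248298.1) | C/C=C(/C)C(=O)O[C@H]1CC(C)(C)[C@H]2CC=C(C)[C@@H](CC[C@@H](C)CC(=O)O)[C@@]2(C)C1 | target

**Step count**
Total step count: 19 (17 in the main line, 2 for the ylide precursor). Longest linear sequence: 17 steps (steps 1–12 and 15–19).

**Steps most likely to fail, with fallbacks**

Step 9 (key cycloaddition). The endo preference may be lost (trans-fused adduct through the exo mode), the facial control by C2 may be incomplete, or the cycloaddition at the hindered β,β-disubstituted enoate may be slow and allow the allene to oligomerise. Fallback: switch to the aldehyde dienophile and a Lewis-acid-promoted cycloaddition at low temperature, where endo control is stronger. Setting out from 13, i-Bu2AlH (CH2Cl2, −78 °C) should give the Z-allylic alcohol F1, MnO2 (CH2Cl2, rt) the Z-enal F2, and Stille coupling with 14 as in step 8 the vinylallene enal F3. Me2AlCl (CH2Cl2, −78 to −20 °C) should then give the cis-fused bicyclic aldehyde F4, which NaBH4 (MeOH, 0 °C) reduces to 17, where the route is rejoined.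

Step 11 (1,4-reduction). The allyl anion may be protonated at C8 instead of C6 (1,2-reduction that leaves the alkene at C6=C7), or reduction may be incomplete. Fallback: avoid electron transfer and fix the alkene position by enolate chemistry. From 17, NaH, 4-methoxybenzyl chloride and Bu4NI in DMF should give the 4-methoxybenzyl ether F5. Lemieux–Johnson cleavage of the more accessible exocyclic methylene (OsO4 cat., NaIO4, 2,6-lutidine, dioxane–water) should give the C8 enone F6. LiBH(s-Bu)3 in THF at −78 °C followed by PhNTf2 (conjugate reduction, trapping of the regiodefined C7=C8 enolate) should give the enol triflate F7. MeMgBr with Fe(acac)3 (cat.) in THF–NMP at −20 °C should give the C8-methyl ether F8, and DDQ in wet CH2Cl2 returns 18.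

Step 15 (Wittig olefination). The basic ylide may enolise the hindered, α-branched, β,γ-unsaturated aldehyde, with epimerisation at C9 or migration of the C7=C8 bond into conjugation, and olefination between two branched partners may be slow. Fallback: avoid the aldehyde and form the C11–C12 bond directly as an sp3–sp3 bond. From 18, I2, PPh3 and imidazole (CH2Cl2, 0 °C) should give the primary iodide F9. Zinc dust with LiCl in THF should convert 21 into the alkylzinc iodide F10. Alkyl–alkyl Negishi coupling of F9 with F10 (Pd2(dba)3, P(c-C5H9)3, N-methylimidazole, THF–NMP, 80 °C) should give 25 directly, so that steps 12, 15 and 16 are bypassed.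

**Further compounds**
F1 | step 9 | (2Z,5R,8E)-5-((tert-butyldimethylsilyl)oxy)-9-iodo-3,7,7-trimethylnona-2,8-dien-1-ol | I/C=C/C(C)(C)C[C@H](O[Si](C)(C)C(C)(C)C)C/C(C)=C\CO
F2 | step 9 | (2Z,5R,8E)-5-((tert-butyldimethylsilyl)oxy)-9-iodo-3,7,7-trimethylnona-2,8-dienal | I/C=C/C(C)(C)C[C@H](O[Si](C)(C)C(C)(C)C)C/C(C)=C\C=O
F3 | step 9 | (2Z,5R,8E)-5-((tert-butyldimethylsilyl)oxy)-3,7,7-trimethyldodeca-2,8,10,11-tetraenal | C=C=C/C=C/C(C)(C)C[C@H](O[Si](C)(C)C(C)(C)C)C/C(C)=C\C=O
F4 | step 9 | (1R,4aR,7S,8aS)-7-((tert-butyldimethylsilyl)oxy)-5,5,8a-trimethyl-2-methylene-1,2,4a,5,6,7,8,8a-octahydronaphthalene-1-carbaldehyde | CC(C)(C)[Si](C)(C)O[C@H]1CC(C)(C)[C@H]2C=CC(=C)[C@@H](C=O)[C@@]2(C)C1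
F5 | step 11 | 4-methoxybenzyl ether of 17 (on the C11 oxygen; stereocentres as in 17) | CC(C)(C)[Si](C)(C)O[C@H]1CC(C)(C)[C@H]2C=CC(=C)[C@@H](COCc3ccc(OC)cc3)[C@@]2(C)C1
F6 | step 11 | C8 ketone (cyclohex-2-enone with C6=C7) carrying the C11 4-methoxybenzyl ether and C2 OTBS; stereocentres as in 17 | CC(C)(C)[Si](C)(C)O[C@H]1CC(C)(C)[C@H]2C=CC(=O)[C@@H](COCc3ccc(OC)cc3)[C@@]2(C)C1
F7 | step 11 | C7=C8 enol triflate (OTf on C8) of the ketone from F6; stereocentres as in 17 | CC(C)(C)[Si](C)(C)O[C@H]1CC(C)(C)[C@H]2CC=C(OS(=O)(=O)C(F)(F)F)[C@@H](COCc3ccc(OC)cc3)[C@@]2(C)C1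
F8 | step 11 | 4-methoxybenzyl ether of 18 (on the C11 oxygen; stereocentres as in 18) | CC(C)(C)[Si](C)(C)O[C@H]1CC(C)(C)[C@H]2CC=C(C)[C@@H](COCc3ccc(OC)cc3)[C@@]2(C)C1
F9 | step 15 | primary iodide of 18 (C11–I in place of C11–OH; stereocentres as in 18) | CC(C)(C)[Si](C)(C)O[C@H]1CC(C)(C)[C@H]2CC=C(C)[C@@H](CI)[C@@]2(C)C1
F10 | step 15 | (S)-(4-methoxy-2-methyl-4-oxobutyl)zinc iodide | COC(=O)C[C@H](C)C[Zn]I
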